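## The problem

Positions follow germacrane numbering: C1 carries the methoxy group, C4=C5 is the E alkene, C6 bears the lactone oxygen, C7 is the ring-fusion CH, C8 bears the ester oxygen, C9 is the ketone, C10 carries a methyl group, and C11–C12 complete the α-methyl-γ-lactone. Target 35 is a ten-membered carbocycle cis-fused at C6/C7 to that lactone, so a medium ring containing an E-trisubstituted alkene must be closed against strain and entropy. There are eight stereocentres: 1S, 6S, 7S, 8R, 10S and 11S on the core, and 2S,3R in the 2,3-dimethyloxirane-2-carboxylate. C6, C7, C8 and C11 are contiguous and can be set in an open chain. C6 and C7 come from one aldol event, C11 from alkylation of the lactone on the face away from the C7 branch, and C8 from 1,2- and 1,3-induction by C7 and C6. C1 and C10 are remote from this block and can only be controlled by the conformation of the finished ring. The fragile groups are the epoxy ester (acid, nucleophiles, methoxide), the β-methoxy ketone (E1cB loss of methanol), the ketone α-carbons C8 and C10, the allylic lactone C6–O bond, and any free C8 hydroxyl, which is γ to C12 and can translactonize. The enabling feature is that the β-methoxy ketone C1–C10–C9 is the methanol adduct of a C1=C10 enone. The C9–C10 bond of that enone joins a carbon that can be a vinyl iodide (C10) to one that can be an aldehyde (C9), and closing the ring there creates only a C9 carbinol that is later oxidized away.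

## Retrosynthesis

**C8–O acyl bond.** Target 35 is cut into hydroxy ketone 29 and epoxy acid 33. The epoxy ester would not survive the methoxide, hydride or organometallic steps that come earlier, so it is attached last. The forward step must acylate a hindered α-ketol faster than that ketol attacks C12. Acid 33 is traced through epoxy alcohol 32 and allylic alcohol 31 to tiglic acid 30. The two oxirane C–O bonds are cut, and a reagent-controlled epoxidation of 31 must set both centres.

**C1–OMe and C10–H bonds.** Hydroxy ketone 29 comes from silyl ether 28, and 28 from enone 27 by removing methanol. Two stereocentres disappear, and what remains is a dienone whose functionality sits where the ring can be closed. Carrying C1 and C10 through the synthesis instead would expose a β-methoxy carbonyl unit to every later base. The forward reaction asks for reversible conjugate addition in which the ring conformation selects the face, under base mild enough to spare the lactone and C8.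

**C9–C10 bond (ring closure).** Enone 27 is the oxidation product of dienol 26, which is opened to iodo aldehyde 24. Cutting C1–C2 or C2–C3 would require sp3–sp3 alkylation in a medium ring. Cutting C5–C6 would create the permanent C6 stereocentre during ring closure. Cutting C9–C10 pairs a vinyl iodide with an aldehyde and creates only the disposable C9 carbinol. Precursor 24 is acyclic apart from the lactone. The forward reaction must tolerate the lactone, keep the E geometry and not epimerize the α-silyloxy aldehyde.

**C9 formyl group, C11 methyl and C8–C9 bond.** The aldehyde of 24 is carried as the thiazole of 21. The C11–CH3 bond is cut to give 20, because a lactone enolate with both ring substituents on one face must be methylated from the other. Bringing the methyl group in from the chiral pool was weighed against this. It would place a branched, ester-bearing stereocentre beside the aldol enolate and cost extra steps to tell two carboxyl groups apart. Silyl ether 20 comes from carbinol 19, and the C8–C9 bond is cut to aldehyde 16 and 2-(trimethylsilyl)thiazole 17. A strongly basic acyl-anion equivalent would generate an alkoxide beside the lactone and would enolize a β-acyloxy aldehyde. Compound 17 adds under neutral conditions with silyl transfer to oxygen. The forward step must set 8R, which is the Felkin–Anh/1,3-anti outcome.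

**C6–C7 bond and lactone C–O bond.** Aldehyde 16 comes from the N-acylthiazolidinethione 15. Opening the lactone gives aldol adduct 13 (through hydroxy ester 14), and cutting C6–C7 gives imide 12 and dienal 9. This is the convergent cut: it joins the two halves and sets C6 and C7 under auxiliary control. The aldol must be anti, because only the anti adduct closes to the cis lactone. The thiazolidinethione is chosen because it is reduced straight to the aldehyde without passing through a free primary alcohol.

**Imide 12.** The N–acyl bond is cut to 4-methoxy-4-oxobutanoic acid 10 and (S)-4-benzylthiazolidine-2-thione 11, both commercial.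

**Dienal 9.** The aldehyde is traced to alcohol 8, and the C10–I bond to the alkyne of enynol 6 (hydrozirconation–iodination sets the E iodoalkene). Enynol 6 comes from ester 5. The C4–CH3 bond is cut to enol phosphate 4, whose geometry dictates the E alkene, and 4 comes from keto ester 3. The C2–C3 bond is cut to ethyl acetoacetate 1 and 1-bromobut-2-yne 2. A Horner–Wadsworth–Emmons reaction on the corresponding methyl ketone would be equally short but would give E/Z mixtures at C4=C5.

## Roads not taken

**Alternative 1:** The ten-membered ring is contracted to the trans-1,2-dialkenylcyclohexanol A1. In the forward step KH and 18-crown-6 form the alkoxide, an anionic oxy-Cope rearrangement forms C6–C7 and breaks C4–C9, and chlorotrimethylsilane traps the enolate as silyl enol ether A2.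
- Merits: the ring is made by expansion, so no high dilution and no stoichiometric metal are needed. The chair transition state fixes the E C4=C5 alkene and the C6/C7 relationship. C1 and C10 are set on a six-membered ring, where control is reliable. In these respects this road is better than the chosen one, which rests C1 and C10 on a late conjugate addition.
- Weak points: A1 needs a tertiary carbinol next to a quaternary carbon, each carrying an alkenyl group of defined geometry (one a Z-alkoxyvinyl group), and the reactive chair forces the C1 methoxy group axial. After A2, C8 still has to be oxygenated through the enol ether with ring-controlled facial selectivity, and the side chain has to be oxidized and lactonized after removal of the 4-methoxybenzyl group, which is about seven further steps.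
- Comparison: the chosen plan offers a convergent assembly from two simple pieces, C6, C7 and C8 set in open-chain reactions at the correct oxidation level, and only four steps after ring closure.

**Alternative 2:** The C5–C6 bond and the C4–methyl bond are cut, giving the acyclic ynal A3. In the forward step Ni(COD)2 couples the alkyne terminus with the C6 aldehyde while Me2Zn delivers methyl to C4, giving cyclodecenol A4.
- Merits: nickel is catalytic, and the E alkene, the C6 carbinol and the ring form in one step. C1 and C10 are set beforehand by open-chain chemistry. The steps after closure (lactonization, desilylation, esterification) are no more numerous than in the chosen plan. On metal economy and on C1/C10 control this road is at least as good.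
- Weak points: C6 is created during ring closure under substrate control only, and it is permanent. A terminal alkyne can close in the exo or the endo sense. A3 holds a β-methoxy ketone and an α-silyloxy ketone, which Me2Zn and low-valent nickel can enolize, eliminate or engage in competing coupling, and it must be built as a linear array of five stereocentres.
- Comparison: the chosen plan closes the ring with a precedented medium-ring reaction on a precursor free of the base-sensitive β-methoxy ketone, and its new stereocentre is disposable.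

**Alternative 3:** The C2–C3 bond is cut, giving the allylic carbonate–β-keto sulfone A5. In the forward step Pd(PPh3)4 ionizes the carbonate and the sulfone-stabilized carbanion at C2 attacks the C3 terminus, giving cyclic β-keto sulfone A6 with the E C4=C5 alkene.
- Merits: palladium is catalytic, the nucleophile is soft and stabilized, the bond forms away from stereocentres, and macrocyclizations of this kind have good precedent. On metal economy it is better than the chosen plan.
- Weak points: once C4=C5 exists, the lactone C6–O bond is an allylic carboxylate that zerovalent palladium can ionize, which threatens C6 and the lactone. Attack at the other allyl terminus would give an eight-membered ring, and the alkene geometry depends on the syn/anti allyl isomers. After A6 come desulfonylation, reduction of the C1 ketone (facial control by the ring, as in the chosen plan), O-methylation, protecting-group exchange, oxidation at C9 and esterification, which is six steps or more.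
- Comparison: both plans rely on the macrocycle for C1. The chosen plan has fewer steps after closure and forms the ring at carbons whose functionality is exactly what the target needs.

Key step: step 15

Assumption: metal enolates, alkoxides and other simple conjugate bases of numbered compounds are treated as forms of those compounds and carry no number of their own.
Assumption: dienol 26 is drawn as the 9S epimer expected from Felkin–Anh addition; the 9R epimer serves equally.

## Route

Step 1
Reactants: 1 ethyl acetoacetate; 2 1-bromobut-2-yne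
Product: 3 ethyl 3-oxooct-6-ynoate
Conditions: NaH, THF, 0 °C; n-BuLi, 0 °C; then 2, 0 °C → rt
Reagents that add atoms: none
Why: Alkylation of the acetoacetate dianion: the second deprotonation creates the more nucleophilic γ-carbanion, which displaces the propargylic bromide by SN2 at CH2 and forms the C2–C3 bond; the internal alkyne is inert.

Step 2
Reactants: 3 ethyl 3-oxooct-6-ynoate
Product: 4 ethyl (Z)-3-(diethoxyphosphoryloxy)oct-2-en-6-ynoate
Conditions: NaH, Et2O, 0 °C; ClP(O)(OEt)2, 0 °C → rt
Reagents that add atoms: diethyl chlorophosphate, CCOP(=O)(Cl)OCC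
Why: O-Phosphorylation of the chelated sodium enolate of a β-keto ester gives the Z enol phosphate (phosphate oxygen cis to the ester), which fixes the geometry of the later C4=C5 alkene.

Step 3
Reactants: 4 ethyl (Z)-3-(diethoxyphosphoryloxy)oct-2-en-6-ynoate
Product: 5 ethyl (E)-3-methyloct-2-en-6-ynoate
Conditions: Me2CuLi (from MeLi and CuI), Et2O, −78 → −45 °C
Reagents that add atoms: lithium dimethylcuprate, [Li+].C[Cu-]C
Why: Cuprate substitution of a β-phosphoryloxy enoate (conjugate addition–elimination) proceeds with retention, so methyl takes the position cis to the ester and the E-trisubstituted enoate should form as one geometric isomer; the internal alkyne does not react with the cuprate.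

Step 4
Reactants: 5 ethyl (E)-3-methyloct-2-en-6-ynoate
Product: 6 (E)-3-methyloct-2-en-6-yn-1-ol
Conditions: i-Bu2AlH (2.2 equiv), CH2Cl2, −78 °C; aq. potassium sodium tartrate
Reagents that add atoms: none
Why: 1,2-Reduction of a conjugated ester to the allylic alcohol by i-Bu2AlH; the alkyne and the alkene geometry are untouched.

Step 5
Reactants: 6 (E)-3-methyloct-2-en-6-yn-1-ol
Product: 8 (2E,6E)-7-iodo-3-methylocta-2,6-dien-1-ol, via alkenylzirconocene 7 (not isolated)
Conditions: Cp2Zr(H)Cl (3 equiv), THF, rt → 45 °C; then I2, 0 °C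
Reagents that add atoms: iodine, II
Why: Hydrozirconation–iodination of a methyl-substituted internal alkyne: the first equivalent is consumed by the hydroxyl, syn addition of Zr–H follows, and excess reagent with gentle warming equilibrates zirconium to the less hindered methyl-bearing carbon. Iodinolysis with retention gives the E-2-iodo-2-alkene, and the trisubstituted allylic alkene is too hindered to react.

Step 6
Reactants: 8 (2E,6E)-7-iodo-3-methylocta-2,6-dien-1-ol
Product: 9 (2E,6E)-7-iodo-3-methylocta-2,6-dienal
Conditions: MnO2, CH2Cl2, rt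
Reagents that add atoms: none
Why: MnO2 oxidizes only the allylic alcohol, does not isomerize the enal and leaves the vinyl iodide alone.

Step 7
Reactants: 10 4-methoxy-4-oxobutanoic acid; 11 (S)-4-benzylthiazolidine-2-thione
Product: 12 methyl 4-[(S)-4-benzyl-2-thioxothiazolidin-3-yl]-4-oxobutanoate
Conditions: EDC·HCl, DMAP (cat.), CH2Cl2, 0 °C → rt
Reagents that add atoms: none
Why: Carbodiimide-mediated N-acylation of the thiazolidinethione, the standard entry to N-acylthiazolidinethiones; the methyl ester is inert.

Step 8
Reactants: 12 methyl 4-[(S)-4-benzyl-2-thioxothiazolidin-3-yl]-4-oxobutanoate; 9 (2E,6E)-7-iodo-3-methylocta-2,6-dienal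
Product: 13 methyl (3S,4S,5E,9E)-3-[(S)-4-benzyl-2-thioxothiazolidine-3-carbonyl]-10-iodo-6-methyl-4-(trimethylsilyloxy)undeca-5,9-dienoate
Conditions: MgBr2·OEt2 (0.2 equiv), Et3N, TMSCl, EtOAc, rt
Reagents that add atoms: chlorotrimethylsilane, C[Si](C)(C)Cl
Why: Magnesium halide-catalysed direct anti-aldol addition of an N-acylthiazolidinethione to an unsaturated aldehyde: soft enolization occurs only at the imide α-carbon (C7), the Z magnesium enolate adds on the face opposite the benzyl group through a boat-like transition state, and silylation of the aldolate turns the catalyst over and blocks retro-aldol. The auxiliary fixes C7 (S) and the anti topology fixes C6 (S), the relationship that later closes to the cis lactone.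

Step 9
Reactants: 13 methyl (3S,4S,5E,9E)-3-[(S)-4-benzyl-2-thioxothiazolidine-3-carbonyl]-10-iodo-6-methyl-4-(trimethylsilyloxy)undeca-5,9-dienoate
Product: 15 (S)-4-benzyl-3-{(2S,3S)-2-[(1E,5E)-6-iodo-2-methylhepta-1,5-dien-1-yl]-5-oxotetrahydrofuran-3-carbonyl}thiazolidine-2-thione, via hydroxy ester 14 (not isolated)
Conditions: 1 M HCl, THF, 0 °C; then PPTS (cat.), PhMe, 50 °C
Reagents that add atoms: none
Why: Mild acid cleaves the trimethylsilyl ether, and the freed C6 hydroxyl closes onto the γ-placed methyl ester (5-exo-trig lactonization); an anti aldol adduct necessarily gives the lactone with C5 and C8 cis.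

Step 10
Reactants: 15 (S)-4-benzyl-3-{(2S,3S)-2-[(1E,5E)-6-iodo-2-methylhepta-1,5-dien-1-yl]-5-oxotetrahydrofuran-3-carbonyl}thiazolidine-2-thione
Product: 16 (2S,3S)-2-[(1E,5E)-6-iodo-2-methylhepta-1,5-dien-1-yl]-5-oxotetrahydrofuran-3-carbaldehyde
Conditions: i-Bu2AlH (1.1 equiv), CH2Cl2, −78 °C; aq. potassium sodium tartrate; short silica pad, used at once
Reagents that add atoms: none
Why: N-Acylthiazolidinethiones are reduced by one equivalent of i-Bu2AlH at −78 °C to a chelated hemiaminal that releases the aldehyde only on work-up. This activated amide is far more electrophilic than the lactone, and no alkoxide or free primary alcohol is formed that could translactonize.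

Step 11
Reactants: 16 (2S,3S)-2-[(1E,5E)-6-iodo-2-methylhepta-1,5-dien-1-yl]-5-oxotetrahydrofuran-3-carbaldehyde; 17 2-(trimethylsilyl)thiazole
Product: 19 (4R,5S)-4-[(R)-hydroxy(thiazol-2-yl)methyl]-5-[(1E,5E)-6-iodo-2-methylhepta-1,5-dien-1-yl]dihydrofuran-2(3H)-one, via O-trimethylsilyl adduct 18 (not isolated)
Conditions: 17 (1.5 equiv), CH2Cl2, 0 °C → rt; then 1 M HCl, THF, 0 °C
Reagents that add atoms: none
Why: Thiazole-based formyl-anion homologation: 17 adds to aldehydes without base or catalyst and transfers silicon to oxygen, so no alkoxide appears beside the lactone and the elimination-prone aldehyde meets no base. C8 (R) is expected from Felkin–Anh attack anti to the C7–C6 bond (C6 is the large oxygen-bearing α-substituent, C11H2 the medium one), reinforced by 1,3-anti induction from the C6 oxygen in this anti-configured aldehyde.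

Step 12
Reactants: 19 (4R,5S)-4-[(R)-hydroxy(thiazol-2-yl)methyl]-5-[(1E,5E)-6-iodo-2-methylhepta-1,5-dien-1-yl]dihydrofuran-2(3H)-one
Product: 20 (4S,5S)-4-[(R)-(tert-butyldimethylsilyloxy)(thiazol-2-yl)methyl]-5-[(1E,5E)-6-iodo-2-methylhepta-1,5-dien-1-yl]dihydrofuran-2(3H)-one
Conditions: TBSOTf, 2,6-lutidine, CH2Cl2, −78 °C
Reagents that add atoms: tert-butyldimethylsilyl trifluoromethanesulfonate, CC(C)(C)[Si](C)(C)OS(=O)(=O)C(F)(F)F
Why: Fast silylation of the hindered secondary alcohol by the silyl triflate with a weak pyridine base; the C8 hydroxyl is capped before it can attack C12 (the C7 descriptor changes only through priority).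

Step 13
Reactants: 20 (4S,5S)-4-[(R)-(tert-butyldimethylsilyloxy)(thiazol-2-yl)methyl]-5-[(1E,5E)-6-iodo-2-methylhepta-1,5-dien-1-yl]dihydrofuran-2(3H)-one
Product: 21 (3S,4S,5S)-4-[(R)-(tert-butyldimethylsilyloxy)(thiazol-2-yl)methyl]-5-[(1E,5E)-6-iodo-2-methylhepta-1,5-dien-1-yl]-3-methyldihydrofuran-2(3H)-one
Conditions: LiN(SiMe3)2 (1.1 equiv), THF, −78 °C; MeI, −78 → −40 °C
Reagents that add atoms: iodomethane, CI
Why: Alkylation of a γ-butyrolactone enolate anti to its β-substituent: the C7 side chain and the C6 dienyl group lie on the same face, so iodomethane enters from the other face and C11 (S) forms with methyl trans to C8; the enolate has no β-leaving group.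

Step 14
Reactants: 21 (3S,4S,5S)-4-[(R)-(tert-butyldimethylsilyloxy)(thiazol-2-yl)methyl]-5-[(1E,5E)-6-iodo-2-methylhepta-1,5-dien-1-yl]-3-methyldihydrofuran-2(3H)-one
Product: 24 (R)-2-(tert-butyldimethylsilyloxy)-2-{(2S,3S,4S)-2-[(1E,5E)-6-iodo-2-methylhepta-1,5-dien-1-yl]-4-methyl-5-oxotetrahydrofuran-3-yl}acetaldehyde, via N-methylthiazolium triflate 22 (not isolated), via N-methylthiazolidine 23 (not isolated)
Conditions: MeOTf, MeCN, 0 °C → rt; NaBH4, MeOH, −10 °C; CuCl2·2H2O, CuO, MeCN/H2O, rt
Reagents that add atoms: water, O
Why: Thiazole-to-formyl unmasking by N-methylation, hydride reduction to the thiazolidine and copper-assisted hydrolysis of this N,S-acetal. The sequence is close to neutral, so the α-silyloxy aldehyde keeps its C8 configuration, and the lactone, vinyl iodide and silyl ether are spectators.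

Step 15
Reactants: 24 (R)-2-(tert-butyldimethylsilyloxy)-2-{(2S,3S,4S)-2-[(1E,5E)-6-iodo-2-methylhepta-1,5-dien-1-yl]-4-methyl-5-oxotetrahydrofuran-3-yl}acetaldehyde
Product: 26 (6S,7S,8R,9S,11S)-8-(tert-butyldimethylsilyloxy)-9-hydroxygermacra-1(10)E,4E-dien-12,6-olide, via alkenylchromium dichloride 25 (not isolated)
Conditions: CrCl2 (10 equiv), NiCl2 (0.1 equiv), DMSO/THF, rt, slow addition of 24 to 0.003 M
Reagents that add atoms: none
Why: Zerovalent nickel, formed from NiCl2 by reduction with CrCl2, inserts into the C10–I bond with retention of the E geometry, and transmetalation to trivalent chromium gives alkenylchromium 25, which adds to the C9 aldehyde (Nozaki–Hiyama–Kishi reaction). The closest known reaction type is the intramolecular nickel/chromium-mediated coupling of alkenyl iodides with aldehydes used to close nine- to eleven-membered rings. The ten-membered carbocycle is closed end to end by a 10-exo-trig addition of C10 to the aldehyde carbon, forming the C9–C10 bond. The one new stereocentre, C9, is governed by the C8 silyloxy group (Felkin–Anh, anti to the C–O bond) and the ring-forming conformation and should be mainly 9S, but step 16 oxidizes both epimers to the same ketone. Chemoselectivity comes from the reagent: alkenylchromium species add to aldehydes and ignore lactones, silyl ethers and isolated alkenes, and the medium is not basic, so C8 does not epimerize. The E geometry of C1=C10 follows from the configurational stability of the trisubstituted alkenylchromium. Cyclization must beat intermolecular coupling: the cis-fused lactone turns the C5 and C8 arms to the same side, both alkenes are already E, and slow addition keeps the concentration of 24 low.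

Step 16
Reactants: 26 (6S,7S,8R,9S,11S)-8-(tert-butyldimethylsilyloxy)-9-hydroxygermacra-1(10)E,4E-dien-12,6-olide
Product: 27 (6S,7S,8R,11S)-8-(tert-butyldimethylsilyloxy)-9-oxogermacra-1(10)E,4E-dien-12,6-olide
Conditions: Dess–Martin periodinane, NaHCO3, CH2Cl2, 0 °C → rt
Reagents that add atoms: none
Why: Buffered Dess–Martin oxidation of the allylic carbinol; both C9 epimers give the same enone, and the neutral conditions leave C8 untouched.

Step 17
Reactants: 27 (6S,7S,8R,11S)-8-(tert-butyldimethylsilyloxy)-9-oxogermacra-1(10)E,4E-dien-12,6-olide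
Product: 28 (1S,6S,7S,8R,10S,11S)-8-(tert-butyldimethylsilyloxy)-1-methoxy-9-oxogermacr-4E-en-12,6-olide
Conditions: NaOMe (0.1 equiv), MeOH, 0 °C
Reagents that add atoms: methanol, CO
Why: Reversible oxa-Michael addition to the E enone: methoxide should attack C1 on the outer face of the ring conformer, and the C10 enolate is protonated under equilibrating conditions, so C1 (S) and C10 (S) are set under thermodynamic control by the ten-membered ring. Catalytic base at 0 °C is meant to keep the lactone, C8 and C11 intact.

Step 18
Reactants: 28 (1S,6S,7S,8R,10S,11S)-8-(tert-butyldimethylsilyloxy)-1-methoxy-9-oxogermacr-4E-en-12,6-olide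
Product: 29 (1S,6S,7R,8R,10S,11S)-8-hydroxy-1-methoxy-9-oxogermacr-4E-en-12,6-olide
Conditions: HF·pyridine, THF/pyridine, 0 °C → rt
Reagents that add atoms: none
Why: Acidic fluoride desilylation; no alkoxide or basic fluoride is present, which avoids E1cB loss of methanol, epimerization at C8 and attack of O8 on C12 (the C7 descriptor changes only through priority).

Step 19
Reactants: 30 tiglic acid
Product: 31 (E)-2-methylbut-2-en-1-ol
Conditions: LiAlH4, Et2O, 0 °C → rt
Reagents that add atoms: none
Why: Hydride reduction of the conjugated acid to the allylic alcohol; the trisubstituted alkene is not reduced.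

Step 20
Reactants: 31 (E)-2-methylbut-2-en-1-ol
Product: 32 [(2R,3R)-2,3-dimethyloxiran-2-yl]methanol
Conditions: Ti(OiPr)4 (0.1 equiv), D-(−)-diethyl tartrate (0.12 equiv), t-BuOOH, 4 Å molecular sieves, CH2Cl2, −20 °C
Reagents that add atoms: tert-butyl hydroperoxide, CC(C)(C)OO
Why: Sharpless asymmetric epoxidation of an E-trisubstituted allylic alcohol, a favourable substrate class; the D-(−)-tartrate complex delivers oxygen to the face that gives the (2R,3R) epoxide (the L-(+)-tartrate would give 2S,3S).

Step 21
Reactants: 32 [(2R,3R)-2,3-dimethyloxiran-2-yl]methanol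
Product: 33 (2S,3R)-2,3-dimethyloxirane-2-carboxylic acid
Conditions: RuCl3·xH2O (cat.), NaIO4, CCl4/MeCN/H2O, rt
Reagents that add atoms: water, O
Why: Ruthenium tetroxide oxidation (generated catalytically from RuCl3 and NaIO4) of a primary alcohol to the acid through the aldehyde hydrate, a method that spares epoxides; the C2 descriptor changes from R to S only because the carboxyl group outranks C3.

Step 22
Reactants: 33 (2S,3R)-2,3-dimethyloxirane-2-carboxylic acid; 29 (1S,6S,7R,8R,10S,11S)-8-hydroxy-1-methoxy-9-oxogermacr-4E-en-12,6-olide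
Product: 35 (1S,6S,7S,8R,10S,11S)-1-methoxy-9-oxogermacr-4E-en-12,6-olid-8-yl (2S,3R)-2,3-dimethyloxirane-2-carboxylate (CNP0145898.1), via mixed anhydride 34 (not isolated)
Conditions: 2,4,6-trichlorobenzoyl chloride, Et3N, PhMe, rt; then 29, DMAP, PhMe, rt
Reagents that add atoms: none
Why: Yamaguchi esterification: the preformed mixed anhydride is attacked by DMAP at the less hindered epoxy-acyl carbonyl, and the acylpyridinium acylates the hindered C8 hydroxyl. The acid has no α-hydrogen to epimerize, and preforming the anhydride keeps the contact of 29 with base short.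

## Compound list

1 | ethyl acetoacetate | CCOC(=O)CC(C)=O | starting material
2 | 1-bromobut-2-yne | CC#CCBr | starting material
3 | ethyl 3-oxooct-6-ynoate | CCOC(=O)CC(=O)CCC#CC | intermediate
4 | ethyl (Z)-3-(diethoxyphosphoryloxy)oct-2-en-6-ynoate | CCOC(=O)/C=C(\OP(=O)(OCC)OCC)CCC#CC | intermediate
5 | ethyl (E)-3-methyloct-2-en-6-ynoate | CCOC(=O)/C=C(\C)CCC#CC | intermediate
6 | (E)-3-methyloct-2-en-6-yn-1-ol | OC/C=C(\C)CCC#CC | intermediate
7 | alkenylzirconocene chloride from 6 (zirconium on C7 trans to C5; O1 as zirconium alkoxide) | C/C(=C\CC/C(C)=C/CO[Zr](Cl)(C1C=CC=C1)C1C=CC=C1)[Zr](Cl)(C1C=CC=C1)C1C=CC=C1 | intermediate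
8 | (2E,6E)-7-iodo-3-methylocta-2,6-dien-1-ol | OC/C=C(\C)CC/C=C(\C)I | intermediate
9 | (2E,6E)-7-iodo-3-methylocta-2,6-dienal | O=C/C=C(\C)CC/C=C(\C)I | intermediate
10 | 4-methoxy-4-oxobutanoic acid | COC(=O)CCC(=O)O | starting material
11 | (S)-4-benzylthiazolidine-2-thione | S=C1SC[C@H](Cc2ccccc2)N1 | starting material
12 | methyl 4-[(S)-4-benzyl-2-thioxothiazolidin-3-yl]-4-oxobutanoate | COC(=O)CCC(=O)N1[C@@H](Cc2ccccc2)CSC1=S | intermediate
13 | methyl (3S,4S,5E,9E)-3-[(S)-4-benzyl-2-thioxothiazolidine-3-carbonyl]-10-iodo-6-methyl-4-(trimethylsilyloxy)undeca-5,9-dienoate | COC(=O)C[C@@H]([C@@H](O[Si](C)(C)C)/C=C(\C)CC/C=C(\C)I)C(=O)N1[C@@H](Cc2ccccc2)CSC1=S | intermediate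
14 | methyl (3S,4S,5E,9E)-3-[(S)-4-benzyl-2-thioxothiazolidine-3-carbonyl]-4-hydroxy-10-iodo-6-methylundeca-5,9-dienoate | COC(=O)C[C@@H]([C@@H](O)/C=C(\C)CC/C=C(\C)I)C(=O)N1[C@@H](Cc2ccccc2)CSC1=S | intermediate
15 | (S)-4-benzyl-3-{(2S,3S)-2-[(1E,5E)-6-iodo-2-methylhepta-1,5-dien-1-yl]-5-oxotetrahydrofuran-3-carbonyl}thiazolidine-2-thione | O=C1C[C@H](C(=O)N2[C@@H](Cc3ccccc3)CSC2=S)[C@H](/C=C(\C)CC/C=C(\C)I)O1 | intermediate
16 | (2S,3S)-2-[(1E,5E)-6-iodo-2-methylhepta-1,5-dien-1-yl]-5-oxotetrahydrofuran-3-carbaldehyde | O=C1C[C@H](C=O)[C@H](/C=C(\C)CC/C=C(\C)I)O1 | intermediate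
17 | 2-(trimethylsilyl)thiazole | C[Si](C)(C)c1nccs1 | starting material
18 | (4S,5S)-5-[(1E,5E)-6-iodo-2-methylhepta-1,5-dien-1-yl]-4-[(R)-thiazol-2-yl(trimethylsilyloxy)methyl]dihydrofuran-2(3H)-one | O=C1C[C@H]([C@@H](O[Si](C)(C)C)c2nccs2)[C@H](/C=C(\C)CC/C=C(\C)I)O1 | intermediate
19 | (4R,5S)-4-[(R)-hydroxy(thiazol-2-yl)methyl]-5-[(1E,5E)-6-iodo-2-methylhepta-1,5-dien-1-yl]dihydrofuran-2(3H)-one | O=C1C[C@H]([C@@H](O)c2nccs2)[C@H](/C=C(\C)CC/C=C(\C)I)O1 | intermediate
20 | (4S,5S)-4-[(R)-(tert-butyldimethylsilyloxy)(thiazol-2-yl)methyl]-5-[(1E,5E)-6-iodo-2-methylhepta-1,5-dien-1-yl]dihydrofuran-2(3H)-one | O=C1C[C@H]([C@@H](O[Si](C)(C)C(C)(C)C)c2nccs2)[C@H](/C=C(\C)CC/C=C(\C)I)O1 | intermediate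
21 | (3S,4S,5S)-4-[(R)-(tert-butyldimethylsilyloxy)(thiazol-2-yl)methyl]-5-[(1E,5E)-6-iodo-2-methylhepta-1,5-dien-1-yl]-3-methyldihydrofuran-2(3H)-one | O=C1[C@@H](C)[C@H]([C@@H](O[Si](C)(C)C(C)(C)C)c2nccs2)[C@H](/C=C(\C)CC/C=C(\C)I)O1 | intermediate
22 | N-methylthiazolium triflate of 21 | O=C1[C@@H](C)[C@H]([C@@H](O[Si](C)(C)C(C)(C)C)c2scc[n+]2C)[C@H](/C=C(\C)CC/C=C(\C)I)O1.[O-]S(=O)(=O)C(F)(F)F | intermediate
23 | 3-methylthiazolidin-2-yl analogue of 21 (thiazolidine C2 epimers) | O=C1[C@@H](C)[C@H]([C@@H](O[Si](C)(C)C(C)(C)C)C2SCCN2C)[C@H](/C=C(\C)CC/C=C(\C)I)O1 | intermediate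
24 | (R)-2-(tert-butyldimethylsilyloxy)-2-{(2S,3S,4S)-2-[(1E,5E)-6-iodo-2-methylhepta-1,5-dien-1-yl]-4-methyl-5-oxotetrahydrofuran-3-yl}acetaldehyde | I/C(C)=C/CC/C(C)=C/[C@@H]1OC(=O)[C@@H](C)[C@@H]1[C@@H](O[Si](C)(C)C(C)(C)C)C=O | intermediate
25 | alkenylchromium dichloride from 24 (trivalent chromium on C10) | Cl[Cr](Cl)/C(C)=C/CC/C(C)=C/[C@@H]1OC(=O)[C@@H](C)[C@@H]1[C@@H](O[Si](C)(C)C(C)(C)C)C=O | intermediate
26 | (6S,7S,8R,9S,11S)-8-(tert-butyldimethylsilyloxy)-9-hydroxygermacra-1(10)E,4E-dien-12,6-olide | O[C@H]1/C(C)=C/CC/C(C)=C/[C@@H]2OC(=O)[C@@H](C)[C@@H]2[C@H]1O[Si](C)(C)C(C)(C)C | intermediate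
27 | (6S,7S,8R,11S)-8-(tert-butyldimethylsilyloxy)-9-oxogermacra-1(10)E,4E-dien-12,6-olide | O=C1/C(C)=C/CC/C(C)=C/[C@@H]2OC(=O)[C@@H](C)[C@@H]2[C@H]1O[Si](C)(C)C(C)(C)C | intermediate
28 | (1S,6S,7S,8R,10S,11S)-8-(tert-butyldimethylsilyloxy)-1-methoxy-9-oxogermacr-4E-en-12,6-olide | CO[C@H]1CC/C(C)=C/[C@@H]2OC(=O)[C@@H](C)[C@@H]2[C@@H](O[Si](C)(C)C(C)(C)C)C(=O)[C@H]1C | intermediate
29 | (1S,6S,7R,8R,10S,11S)-8-hydroxy-1-methoxy-9-oxogermacr-4E-en-12,6-olide | CO[C@H]1CC/C(C)=C/[C@@H]2OC(=O)[C@@H](C)[C@@H]2[C@@H](O)C(=O)[C@H]1C | intermediate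
30 | tiglic acid | C/C=C(\C)C(=O)O | starting material
31 | (E)-2-methylbut-2-en-1-ol | C/C=C(\C)CO | intermediate
32 | [(2R,3R)-2,3-dimethyloxiran-2-yl]methanol | OC[C@@]1(C)O[C@@H]1C | intermediate
33 | (2S,3R)-2,3-dimethyloxirane-2-carboxylic acid | OC(=O)[C@@]1(C)O[C@@H]1C | intermediate
34 | (2S,3R)-2,3-dimethyloxirane-2-carboxylic 2,4,6-trichlorobenzoic anhydride | O=C(OC(=O)[C@@]1(C)O[C@@H]1C)c1c(Cl)cc(Cl)cc1Cl | intermediate
35 | (1S,6S,7S,8R,10S,11S)-1-methoxy-9-oxogermacr-4E-en-12,6-olid-8-yl (2S,3R)-2,3-dimethyloxirane-2-carboxylate | CO[C@H]1CC/C(C)=C/[C@@H]2OC(=O)[C@@H](C)[C@@H]2[C@@H](OC(=O)[C@@]2(C)O[C@@H]2C)C(=O)[C@H]1C | target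

## Step count and least certain steps

Total: 22 steps. Longest linear sequence: 18 steps (steps 1–6, 8–18 and 22).

**Step 15 (key step).** Intermolecular coupling or simple reductive loss of iodine may outrun ring closure, because forming a ten-membered ring with two E alkenes costs strain and the alkenylchromium species lives long enough to meet a second molecule. The fallback closes the same bond by acylation instead of carbonyl addition and sets out from 24. Exchange of iodine for tin with (Me3Sn)2 and Pd(PPh3)4 would give the stannane aldehyde F1. Pinnick oxidation (NaClO2, NaH2PO4, 2-methylbut-2-ene) would give the stannane acid F2. 1-Chloro-N,N,2-trimethylpropenylamine would give the acid chloride F3 under neutral conditions. An intramolecular Stille acylation (Pd2(dba)3, tri(2-furyl)phosphine, high dilution) would then give enone 27, where the route is rejoined without step 16.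

**Step 8.** Enolization or addition may be slow, or facial selectivity poor, because the ester of the donor competes for magnesium and the sense of induction is inferred from simpler N-acyl groups. The fallback uses the chelate-controlled enolate of the antipodal oxazolidinone and sets out from 10 and 9. Acid 10 is joined to (R)-4-benzyloxazolidin-2-one (pivaloyl chloride, Et3N, then the lithiated oxazolidinone) to give the imide F4. MgCl2, Et3N and chlorotrimethylsilane in EtOAc with 9 should give the anti adduct as its silyl ether F5, because the chelated enolate reacts on the face that the antipodal auxiliary leaves open. Acid treatment as in step 9 passes through the hydroxy ester F6 to the lactone imide F7. LiBH4 (THF, one equivalent of water, 0 °C, cold quench) gives the primary alcohol F8, and Dess–Martin oxidation returns to the route at 16.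

**Step 10.** The lactone may be over-reduced to the lactol, or the lactone carboxylate may be lost by β-elimination from the α-branched aldehyde during work-up. The fallback sets out from 15. N,O-Dimethylhydroxylamine hydrochloride and imidazole displace the auxiliary to give the N-methoxy-N-methylamide F9. Cp2Zr(H)Cl (1.5 equiv, THF, rt) reduces tertiary amides to aldehydes in the presence of esters and lactones, and this returns to the route at 16.

**Step 11.** Facial selectivity at C8 may be poor, because the Felkin–Anh assignment for an aldehyde on a lactone ring rests on analogy with open-chain cases. The fallback sets out from 19 as its mixture of C8 epimers. Dess–Martin oxidation gives the 2-thiazolyl ketone F10. Corey–Bakshi–Shibata reduction with the (S)-2-methyl-oxazaborolidine and catecholborane, in which the heteroaryl group acts as the large substituent, should return the 8R carbinol 19 under reagent control.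

**Step 17.** Methoxide may add to the wrong face of the enone, or the basic medium may epimerize C8 or open the lactone. The fallback forms the C1–O bond under reagent control and sets out from 27. Copper-catalysed asymmetric conjugate borylation (CuCl, NaOt-Bu, a chiral ferrocenyl bisphosphine matched to the 1S face, B2pin2, MeOH) would give the β-boryl ketone F11. Oxidation with NaBO3·4H2O, with retention, gives the β-hydroxy ketone F12. O-Methylation with MeOTf and 2,6-di-tert-butyl-4-methylpyridine returns to the route at 28.

**Step 22.** The free C8 hydroxyl may attack C12 (translactonization), or methanol may be lost under DMAP and Et3N before the hindered acylation is complete. The fallback changes the order of events and sets out from 27. HF·pyridine gives the hydroxy enone F13. Yamaguchi esterification with 33 (through 34) gives the enone ester F14, a substrate with no β-methoxy group to lose. Conjugate addition of methanol with catalytic NaOMe at 0 °C is then the last step and arrives directly at 35; the α,α-disubstituted ester is hindered toward methanolysis.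

## Further compounds

F1 | step 15 | (R)-2-(tert-butyldimethylsilyloxy)-2-{(2S,3S,4S)-4-methyl-2-[(1E,5E)-2-methyl-6-(trimethylstannyl)hepta-1,5-dien-1-yl]-5-oxotetrahydrofuran-3-yl}acetaldehyde | C[Sn](C)(C)/C(C)=C/CC/C(C)=C/[C@@H]1OC(=O)[C@@H](C)[C@@H]1[C@@H](O[Si](C)(C)C(C)(C)C)C=O
F2 | step 15 | (R)-2-(tert-butyldimethylsilyloxy)-2-{(2S,3S,4S)-4-methyl-2-[(1E,5E)-2-methyl-6-(trimethylstannyl)hepta-1,5-dien-1-yl]-5-oxotetrahydrofuran-3-yl}acetic acid | C[Sn](C)(C)/C(C)=C/CC/C(C)=C/[C@@H]1OC(=O)[C@@H](C)[C@@H]1[C@@H](O[Si](C)(C)C(C)(C)C)C(=O)O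
F3 | step 15 | acid chloride of F2 | C[Sn](C)(C)/C(C)=C/CC/C(C)=C/[C@@H]1OC(=O)[C@@H](C)[C@@H]1[C@@H](O[Si](C)(C)C(C)(C)C)C(=O)Cl
F4 | step 8 | methyl 4-[(R)-4-benzyl-2-oxooxazolidin-3-yl]-4-oxobutanoate | COC(=O)CCC(=O)N1[C@H](Cc2ccccc2)COC1=O
F5 | step 8 | methyl (3S,4S,5E,9E)-3-[(R)-4-benzyl-2-oxooxazolidine-3-carbonyl]-10-iodo-6-methyl-4-(trimethylsilyloxy)undeca-5,9-dienoate | COC(=O)C[C@@H]([C@@H](O[Si](C)(C)C)/C=C(\C)CC/C=C(\C)I)C(=O)N1[C@H](Cc2ccccc2)COC1=O
F6 | step 8 | methyl (3S,4S,5E,9E)-3-[(R)-4-benzyl-2-oxooxazolidine-3-carbonyl]-4-hydroxy-10-iodo-6-methylundeca-5,9-dienoate | COC(=O)C[C@@H]([C@@H](O)/C=C(\C)CC/C=C(\C)I)C(=O)N1[C@H](Cc2ccccc2)COC1=O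
F7 | step 8 | (R)-4-benzyl-3-{(2S,3S)-2-[(1E,5E)-6-iodo-2-methylhepta-1,5-dien-1-yl]-5-oxotetrahydrofuran-3-carbonyl}oxazolidin-2-one | O=C1C[C@H](C(=O)N2[C@H](Cc3ccccc3)COC2=O)[C@H](/C=C(\C)CC/C=C(\C)I)O1
F8 | step 8 | (4R,5S)-4-(hydroxymethyl)-5-[(1E,5E)-6-iodo-2-methylhepta-1,5-dien-1-yl]dihydrofuran-2(3H)-one | O=C1C[C@H](CO)[C@H](/C=C(\C)CC/C=C(\C)I)O1
F9 | step 10 | (2S,3S)-2-[(1E,5E)-6-iodo-2-methylhepta-1,5-dien-1-yl]-N-methoxy-N-methyl-5-oxotetrahydrofuran-3-carboxamide | O=C1C[C@H](C(=O)N(C)OC)[C@H](/C=C(\C)CC/C=C(\C)I)O1
F10 | step 11 | (4S,5S)-5-[(1E,5E)-6-iodo-2-methylhepta-1,5-dien-1-yl]-4-(thiazole-2-carbonyl)dihydrofuran-2(3H)-one | O=C1C[C@H](C(=O)c2nccs2)[C@H](/C=C(\C)CC/C=C(\C)I)O1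
F11 | step 17 | 1-(4,4,5,5-tetramethyl-1,3,2-dioxaborolan-2-yl) analogue of 28 (boron in place of the methoxy group, same C1 and C10 geometry) | CC1(C)OB(OC1(C)C)[C@H]2CC/C(C)=C/[C@@H]3OC(=O)[C@@H](C)[C@@H]3[C@@H](O[Si](C)(C)C(C)(C)C)C(=O)[C@H]2C
F12 | step 17 | (1S,6S,7S,8R,10S,11S)-8-(tert-butyldimethylsilyloxy)-1-hydroxy-9-oxogermacr-4E-en-12,6-olide | O[C@H]1CC/C(C)=C/[C@@H]2OC(=O)[C@@H](C)[C@@H]2[C@@H](O[Si](C)(C)C(C)(C)C)C(=O)[C@H]1C
F13 | step 22 | (6S,7R,8R,11S)-8-hydroxy-9-oxogermacra-1(10)E,4E-dien-12,6-olide | O=C1/C(C)=C/CC/C(C)=C/[C@@H]2OC(=O)[C@@H](C)[C@@H]2[C@H]1O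
F14 | step 22 | (6S,7S,8R,11S)-9-oxogermacra-1(10)E,4E-dien-12,6-olid-8-yl (2S,3R)-2,3-dimethyloxirane-2-carboxylate | O=C1/C(C)=C/CC/C(C)=C/[C@@H]2OC(=O)[C@@H](C)[C@@H]2[C@H]1OC(=O)[C@@]1(C)O[C@@H]1C
A1 | alternative 1 | trans-1,2-dialkenylcyclohexanol (C9 carbinol with E-alkenyl side chain; C4 quaternary carbon with Z-2-(4-methoxybenzyloxy)vinyl group) | CO[C@H]1CC[C@@](C)(/C=C\OCc2ccc(OC)cc2)[C@](O)(/C=C/[C@H](C)CO[Si](C)(C)C(C)(C)C)[C@H]1C
A2 | alternative 1 | ring-expanded cyclodecadienyl trimethylsilyl enol ether | CO[C@H]1CC/C(C)=C/[C@H](OCc2ccc(OC)cc2)[C@H]([C@H](C)CO[Si](C)(C)C(C)(C)C)/C=C(\O[Si](C)(C)C)[C@H]1C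
A3 | alternative 2 | acyclic ynal (terminal alkyne for C4/C5, aldehyde at C6) | C#CCC[C@H](OC)[C@H](C)C(=O)[C@H](O[Si](C)(C)C(C)(C)C)[C@H](C=O)[C@H](C)C(=O)OC(C)(C)C
A4 | alternative 2 | cyclodecenol tert-butyl ester | CO[C@H]1CC/C(C)=C/[C@H](O)[C@H]([C@H](C)C(=O)OC(C)(C)C)[C@@H](O[Si](C)(C)C(C)(C)C)C(=O)[C@H]1C
A5 | alternative 3 | allylic methyl carbonate–β-keto sulfone (C5 carbinol epimers) | C=C(C)C(OC(=O)OC)[C@@H]1OC(=O)[C@@H](C)[C@@H]1[C@@H](OCc1ccc(OC)cc1)[C@H](O[Si](C)(C)C(C)(C)C)[C@@H](C)C(=O)CS(=O)(=O)c1ccccc1
A6 | alternative 3 | cyclic β-keto sulfone | O=C1[C@H](S(=O)(=O)c2ccccc2)C/C(C)=C/[C@@H]2OC(=O)[C@@H](C)[C@@H]2[C@@H](OCc2ccc(OC)cc2)[C@H](O[Si](C)(C)C(C)(C)C)[C@H]1C
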